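The vessel is closed, stirred and isothermal, and it holds substrate, partner and free catalyst.

all flasks: free catalyst 10 mol%

| run | substrate | partner | remark |
|---|---|---|---|
| winter | 0.061 M | 2 equiv | run made earlier |
| summer | 0.14 M | 2 equiv | run made earlier |
| dusk | 0.091 M | 4 equiv | run made earlier |
| flask | 0.091 M | 2.00 equiv |  |

| run | time / h | target / % | substrate / % |
|---|---|---|---|
| winter | 1.50 | 1.2 | 81.4 |
| winter | 3.00 | 5.4 | 68.1 |
| winter | 5.00 | 9.5 | 56.7 |
| winter | 6.00 | 11.0 | 52.4 |
| winter | 8.00 | 13.9 | 43.8 |
| winter | 10.0 | 18.2 | 37.7 |
| winter | 12.0 | 19.9 | 32.5 |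
| summer | 0.667 | 0 | 80.8 |
| summer | 2.00 | 4.4 | 60.6 |
| summer | 3.00 | 7.0 | 49.6 |
| summer | 5.00 | 12.5 | 37.2 |
| summer | 8.00 | 18.5 | 25.0 |
| summer | 10.0 | 21.4 | 19.8 |
| summer | 12.0 | 23.6 | 16.0 |
| dusk | 2.50 | 5.0 | 64.8 |
| dusk | 5.00 | 11.5 | 46.5 |
| dusk | 8.00 | 16.4 | 34.0 |
| dusk | 10.0 | 19.3 | 28.6 |
| dusk | 12.0 | 22.9 | 24.0 |

(standard deviation of a reading: 0.5 percentage points)

- what is bound to the catalyst counts as converted

- apparent order in partner when 20% of the substrate are converted (percent change of the rate of making target for one percent more partner charged)
- factor on the rate of making target when 20% of the substrate are converted if free catalyst is charged twice over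

I read the partner's effect from the target at 10.0 h. Winter gives 18.2% and summer 21.4%, both with 2 equiv of partner. Weighted by the logarithm of the substrate charge, with 0.481 on summer, they give an estimate of 19.7% for the flask's charge. Dusk has that substrate charge with partner doubled, and it gives 19.3%. The gap is 0.40 percentage points, and a reading scatters by 0.5 points. The logarithm of the target ratio over that of the partner ratio is −0.0326. This is my partner exponent. It reads accumulated target, not the rate at 20%, so it is a stand-in. I commit to an order near zero, and to 19.7% of target in the flask at 10.0 h.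

The forecast says an order of 0.15, from −0.1 to 0.5, on the grounds that “Partner therefore has little effect”, and a factor of 1.6, from 1.1 to 2.1. Its order is higher than my exponent.

The flask gives an order of 0.010 and a factor of 1.56.

    2 free catalyst → spent catalyst (k = 0.160 /M/min)
    catalyst intermediate D → free catalyst + target (k = 0.780 /min)
    catalyst intermediate C → catalyst intermediate D (k = 0.0200 /min)
    catalyst intermediate B ⇌ released group + catalyst intermediate C (K = 0.0540 M, k = 0.0240 /min)
    2 substrate → self-condensation product (k = 0.0150 /M/min)
    partner + free catalyst → catalyst intermediate A (k = 6.60 /M/min)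
    substrate + catalyst intermediate A ⇌ catalyst intermediate B (K = 11.0 /M, k = 0.270 /M/min)

In the flask, the step of partner with free catalyst into catalyst intermediate A gives free catalyst a half-life by that step of 0.62 min at 2.41 h and 0.68 min at 10.0 h. Between 1.00 h and 10.0 h free catalyst goes from 0.333% to 0.225% of the catalyst charged, and catalyst intermediate A, the resting state, climbs from 54.8% to 74.9% of it, while self-condensation product reaches 49.6% of the substrate charged. The flask's target at 10.0 h is 19.7% against my estimate of 19.7%; set against the dusk readings, the partner exponent is −0.0302 at that time and 0.0465 at 5.00 h.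

The data were generated by integration with constants of no real substance, and the scatter is random.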